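**Charge alder.** Its partner stands at 3.04 times the maple charge, above the partner of maple, birch, ash and cedar, so you are extrapolating, and one reading at 24 min has to test the extrapolation.

| flask | starting material | partner | target | time |
|---|---|---|---|---|
| maple | 0.0500 M | 0.125 M |  |  |
| birch | 0.0200 M | 0.0950 M |  |  |
| ash | 0.150 M | 0.125 M |  |  |
| cedar | 0.0500 M | 0.125 M | 0.0250 M |  |
| alder | 0.0170 M | 0.380 M |  | 24 min |

| run | time / min | [target] / M |
|---|---|---|
| maple run | 1.8 | 0.0061 |
| maple run | 5.5 | 0.0164 |
| maple run | 11 | 0.0235 |
| maple run | 17 | 0.0265 |
| maple run | 24 | 0.0280 |
| birch run | 1.8 | 0.0024 |
| birch run | 5.5 | 0.0058 |
| birch run | 11 | 0.0088 |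
| birch run | 17 | 0.0101 |
| birch run | 24 | 0.0107 |
| ash run | 1.8 | 0.0200 |
| ash run | 5.5 | 0.0458 |
| ash run | 11 | 0.0646 |
| ash run | 17 | 0.0724 |
| ash run | 24 | 0.0765 |
| cedar run | 1.8 | 0.0317 |
| cedar run | 5.5 | 0.0408 |
| cedar run | 11 | 0.0482 |
| cedar run | 17 | 0.0507 |
| cedar run | 24 | 0.0526 |

(each reading ± 4 × 10⁻⁴ M)

- the exponent of [starting material] in the starting rate at the charge of the maple run (at the point where two percent of the starting material have become target) (one fixed amount of target, the same in the runs compared)
- the exponent of [partner] in the starting rate at the charge of the maple run (at the point where two percent of the starting material have become target)
- target in the alder run at 24 min, as a share of the starting material charged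

- Overall: starting material + partner -> target.
- Constant volume, constant temperature.
- The analysis sees a species whether free or bound.
- An order is taken over about fifteen percent of the charge, up and down.

**Target left out.** Charge none in alder. Cedar gains 0.0276 M by 24 min and maple gains 0.0280 M, so these two readings show no effect of added target beyond the scatter of 4 × 10⁻⁴ M.

**Waste number.** At 24 min the target stands at 56.0% of the starting material charged in maple, 53.5% in birch and 51.0% in ash, so I read a side loss competing. Take this as my own assumption: the loss ignores partner, and target formation follows the square root of partner. Then waste rate over target rate equals W divided by the square root of partner, the inverse of a selectivity factor. Call W the waste number. Each target uses one partner, so this rate ratio integrates in closed form: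

starting material consumed = target + 2W(√partner at start − √partner now).

The 24 min readings give W as 0.261 in maple, 0.260 in birch and 0.276 in ash, in square-root-molar units. These readings count whatever starting material remains at 24 min as waste, and the alder share you are asked about stands at that same time. A first power of partner gives constants of 0.0867 M in maple and 0.0776 M in ash, a wider spread, though these runs barely separate the two forms.

**My reckoning.** Solving the rule for alder with the maple W gives a target share of 70.1%. The assumed square root puts the order in partner near 0.5. I put the order in starting material near 1, since the ash reading over the maple reading at 1.8 min is 3.28 for a charge ratio of 3.00.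

**The forecast.** It gives an order of 1 in starting material, 0.38 in partner and an alder share of 81%, on the ground that “starting material is consumed first order, independent of partner”. It differs from my reckoning in the partner order and the alder share. The two alder shares lie 4.65 scatter widths apart, so watch the 24 min reading.

**The result.** Alder gives 71.6%, and the orders are 1.0 in starting material and 0.54 in partner.

    starting material + partner → target + by-product (7.080 M⁻¹ min⁻¹)
    starting material → decomposed substrate (0.06120 min⁻¹)
    2 partner ⇌ idle reagent dimer, settled at all times (355.0 M⁻¹)

**Waste number again.** Tying up partner as idle reagent dimer moves the readings by 81 scatter widths, root mean square. Alder's own share gives a waste number of 0.242, against 0.261 from maple. In the birch run, target reaches half of the starting material charged at 17.7 min, and the closed form with alder's waste number estimates the starting material consumed by then at 90.4% of the birch charge.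

All runs were computed on assumed constants; the scatter is artificial.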